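**Plan** (primed locants = cyclohexane ring, unprimed = chromene)

1. Retrosynthetic cuts: the pyran ring at C3=C4 (ring-closing metathesis) and at O1–C2 (palladium-catalysed asymmetric allylic etherification of vinylphenol 25 with carbonate 16); the side chain at its CH2–C(CH3)= bond (B-alkyl Suzuki coupling of 10 with vinyl iodide 13).
2. Carbocycle: the C3′–CH3 bond together with the exocyclic C2′=CH2 (copper-catalysed SN2′ methylation of allylic chloride 9), then the ring bond C1′–C6′ (one-carbon ring expansion).
3. Enabling feature: the quaternary ring carbon C1′ (CH3, side chain) is bonded directly to the sp2 ring carbon C2′. With C2′ as C=O and the first chain carbon as CH2OH this is the α-quaternary β-hydroxy ketone that a semipinacol shift delivers, so the six-membered ring maps onto 1-(2-methyloxiran-2-yl)cyclopentanol 4, whose two ring CH2 groups beside the carbinol carbon are equivalent.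
4. Forward order: cyclopentanol 4 (glycidate 1 plus a C4 di-Grignard reagent) → cyclohexanone 5 (ring expansion) → diene 8 → chloride 9 → triene 10 → chain (15, 16) → aryl ether 26 → pyran ring 27 last → diol 28.
5. Stereochemistry: C1′ from the chiral-pool epoxide 1 by a stereospecific anti 1,2-shift; C3′ from a chiral copper–phosphoramidite catalyst; C2 from a chiral palladium–diphosphine catalyst acting on the (Z)-carbonate.

Key step: step 2

Assumption: methyl (S)-2-methylglycidate 1 is taken as a catalogue chiral building block, and the ligand antipode named in step 15 follows the published induction model; the other antipode is used if a test run shows the opposite sense. In step 6 a test run settles the choice of ligand antipode.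

**Step 1**
Reactants: 1 methyl (2S)-2-methyloxirane-2-carboxylate; 2 1,4-dibromobutane
Product: 4 1-[(2S)-2-methyloxiran-2-yl]cyclopentan-1-ol, via butane-1,4-diylbis(magnesium bromide) 3 (not isolated)
Conditions: 2, Mg, THF, 40 °C; then 1, THF, −78 → 0 °C; aq NH4Cl
Reagents that add atoms: none
Why: Double Grignard addition to an ester (acyl substitution, then ring-closing attack of the second C–Mg bond on the ketone) should build the cyclopentanol faster than the hindered 2,2-disubstituted epoxide is opened at low temperature; the epoxide stereocentre is not touched.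

**Step 2**
Reactants: 4 1-[(2S)-2-methyloxiran-2-yl]cyclopentan-1-ol
Product: 5 (2R)-2-(hydroxymethyl)-2-methylcyclohexan-1-one
Conditions: BF3·OEt2 (1.0 equiv), CH2Cl2, −78 → −30 °C; aq NaHCO3
Reagents that add atoms: none
Why: BF3 binds the epoxide oxygen, the C–O bond at the tertiary epoxide carbon weakens, and a cyclopentane C–C bond lying antiperiplanar to it shifts to that carbon while the carbinol oxygen forms the C=O (concerted 1,2-alkyl shift, semipinacol rearrangement). The closest known reaction type is the Lewis-acid rearrangement of tertiary 2,3-epoxy alcohols to β-hydroxy ketones with ring enlargement of cyclobutanols and cyclopentanols. No new ring-closing attack takes place: the six-membered ring arises because the former epoxide carbon is inserted between the carbinol carbon and one ring CH2 of the five-membered ring (ring expansion by one atom). The new quaternary stereocentre is controlled by the epoxide stereocentre, since the migrating carbon enters anti to the departing oxygen, so (S)-4 should give (R)-5 with inversion. The step needs carbon migration to win over hydride shift and external nucleophilic opening, which the electron-rich C–C bond beside the hydroxyl-bearing carbon, the tertiary epoxide terminus and the low temperature should secure; no choice between the two ring CH2 groups is needed because both are equivalent and lead to the same product.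

**Step 3**
Reactants: 5 (2R)-2-(hydroxymethyl)-2-methylcyclohexan-1-one
Product: 6 (1R)-1-methyl-2-oxocyclohexane-1-carbaldehyde
Conditions: Dess–Martin periodinane, CH2Cl2, 0 °C → rt
Reagents that add atoms: none
Why: Dess–Martin oxidation of the primary alcohol under non-basic conditions avoids retro-aldol loss of formaldehyde, and the quaternary α-carbon cannot epimerize.

**Step 4**
Reactants: 6 (1R)-1-methyl-2-oxocyclohexane-1-carbaldehyde
Product: 8 (1R)-1-ethenyl-1-methyl-2-methylidenecyclohexane, via (2R)-2-ethenyl-2-methylcyclohexan-1-one 7 (not isolated)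
Conditions: Ph3PCH3Br (3.2 equiv), KN(SiMe3)2 (3.0 equiv), THF, −78 °C → reflux
Reagents that add atoms: methyltriphenylphosphonium bromide, C[P+](c1ccccc1)(c1ccccc1)c1ccccc1.[Br-]
Why: Double Wittig methylenation, in which the aldehyde should react at −78 °C and the hindered ketone with the excess alkoxide-free ylide at reflux; the stereocentre is quaternary and is not affected.

**Step 5**
Reactants: 8 (1R)-1-ethenyl-1-methyl-2-methylidenecyclohexane
Product: 9 (6R)-1-(chloromethyl)-6-ethenyl-6-methylcyclohex-1-ene
Conditions: Ca(OCl)2, solid CO2, CH2Cl2/H2O, 0 °C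
Reagents that add atoms: calcium hypochlorite, [Ca+2].[O-]Cl.[O-]Cl
Why: Ene-type allylic chlorination with HOCl, in which electrophilic chlorine adds to the terminal carbon of the electron-rich 1,1-disubstituted alkene and the only allylic ring hydrogens (C3) are lost so that the double bond moves into the ring; the vinyl group is less nucleophilic and has no allylic hydrogen.

**Step 6**
Reactants: 9 (6R)-1-(chloromethyl)-6-ethenyl-6-methylcyclohex-1-ene
Product: 10 (1R,3R)-1-ethenyl-1,3-dimethyl-2-methylidenecyclohexane
Conditions: MeMgBr (1.2 equiv, Et2O, slow addition), Cu(O2CC4H3S) (copper thiophene-2-carboxylate, 3 mol %), BINOL-derived N,N-bis[1-(2-methoxyphenyl)ethyl]phosphoramidite (3.3 mol %; axis and both benzylic centres of like configuration; the enantiomer that gives 10), CH2Cl2, −78 °C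
Reagents that add atoms: methylmagnesium bromide, C[Mg]Br
Why: Copper-catalysed asymmetric allylic alkylation (SN2′) of a 2-substituted endocyclic allylic chloride with a Grignard reagent should deliver methyl to the ring CH= carbon and regenerate the exocyclic methylene; the chiral monovalent copper–phosphoramidite catalyst selects the face and sets the (3R) centre (CH3 trans to the C1 methyl), the neighbouring quaternary centre (CH3 versus vinyl) biasing the faces only weakly.

**Step 7**
Reactants: 11 but-2-yn-1-ol
Product: 13 (2Z)-3-iodobut-2-en-1-ol, via the cyclic sodium alkenylalanate 12 (not isolated)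
Conditions: NaAlH2(OCH2CH2OCH3)2, THF, 0 °C → rt; then I2, THF, −78 °C; aq Na2S2O3
Reagents that add atoms: iodine, II
Why: Alkoxide-directed trans-hydroalumination of the propargylic alcohol places aluminium on C3 in a five-membered alanate, and iodinolysis with retention should give the (Z)-vinyl iodide.

**Step 8**
Reactants: 10 (1R,3R)-1-ethenyl-1,3-dimethyl-2-methylidenecyclohexane; 13 (2Z)-3-iodobut-2-en-1-ol
Product: 15 (2Z)-5-[(1R,3R)-1,3-dimethyl-2-methylidenecyclohexyl]-3-methylpent-2-en-1-ol, via the B-alkyl-9-borabicyclo[3.3.1]nonane adduct 14 (not isolated)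
Conditions: 9-BBN (1.1 equiv), THF, 0 °C → rt; then 13, Pd(dppf)Cl2 (5 mol %), aq NaOH, THF, 50 °C
Reagents that add atoms: none
Why: Hydroboration followed by B-alkyl Suzuki–Miyaura coupling, in which 9-BBN should add to the monosubstituted vinyl group in preference to the methylene flanked by a quaternary and a tertiary carbon, and the sp3–sp2 coupling retains the (Z) geometry of 13.

**Step 9**
Reactants: 15 (2Z)-5-[(1R,3R)-1,3-dimethyl-2-methylidenecyclohexyl]-3-methylpent-2-en-1-ol
Product: 16 (2Z)-5-[(1R,3R)-1,3-dimethyl-2-methylidenecyclohexyl]-3-methylpent-2-en-1-yl methyl carbonate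
Conditions: ClCO2Me, pyridine, CH2Cl2, 0 °C
Reagents that add atoms: methyl chloroformate, COC(=O)Cl
Why: O-Acylation of the primary allylic alcohol gives the carbonate that serves as the ionizable group for allylic substitution.

**Step 10**
Reactants: 17 2-methoxybenzene-1,4-diol
Product: 18 2-methoxy-1,4-bis(methoxymethoxy)benzene
Conditions: MOMCl (2.5 equiv), iPr2NEt, CH2Cl2, 0 °C → rt, argon
Reagents that add atoms: chloromethyl methyl ether, COCCl
Why: O-Alkylation of both phenols (MOM protection), chosen because the acetal does not migrate between neighbouring oxygens later.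

**Step 11**
Reactants: 18 2-methoxy-1,4-bis(methoxymethoxy)benzene
Product: 19 1-bromo-4-methoxy-2,5-bis(methoxymethoxy)benzene
Conditions: NBS (1.0 equiv), MeCN, 0 °C
Reagents that add atoms: N-bromosuccinimide, O=C1CCC(=O)N1Br
Why: Electrophilic aromatic bromination should occur para to OCH3 and ortho to one OMOM group, the most activated unhindered position of a 1,2,4-trialkoxybenzene.

**Step 12**
Reactants: 19 1-bromo-4-methoxy-2,5-bis(methoxymethoxy)benzene
Product: 22 4-methoxy-2,5-bis(methoxymethoxy)phenol, via the aryllithium 20 (not isolated), via the lithium aryltrimethoxyborate 21 (not isolated)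
Conditions: n-BuLi, THF, −78 °C; B(OMe)3, −78 → 0 °C; then 30 % H2O2, aq NaOH, 0 °C
Reagents that add atoms: hydrogen peroxide, OO
Why: Bromine–lithium exchange, borylation and oxidative C–B to C–O migration (ipso-hydroxylation) place the phenol oxygen where the bromine was.

**Step 13**
Reactants: 22 4-methoxy-2,5-bis(methoxymethoxy)phenol
Product: 24 2-hydroxy-5-methoxy-3,6-bis(methoxymethoxy)benzaldehyde, via the ortho-hydroxymethyl phenol 23 (not isolated)
Conditions: MgCl2, Et3N, (CH2O)n, MeCN, reflux
Reagents that add atoms: paraformaldehyde (as formaldehyde), C=O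
Why: Magnesium-mediated ortho-formylation of a phenol (Casnati–Skattebøl), in which the magnesium phenoxide directs formaldehyde to the only free ortho position and a second formaldehyde oxidizes the benzylic alkoxide by hydride transfer.

**Step 14**
Reactants: 24 2-hydroxy-5-methoxy-3,6-bis(methoxymethoxy)benzaldehyde
Product: 25 2-ethenyl-4-methoxy-3,6-bis(methoxymethoxy)phenol
Conditions: Ph3PCH3Br (2.5 equiv), KOtBu (2.4 equiv), THF, 0 °C → rt
Reagents that add atoms: methyltriphenylphosphonium bromide, C[P+](c1ccccc1)(c1ccccc1)c1ccccc1.[Br-]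
Why: Wittig methylenation of the salicylaldehyde with excess ylide (the first equivalent of base only forms the phenoxide) should give the ortho-vinylphenol, which is used without storage.

**Step 15**
Reactants: 16 (2Z)-5-[(1R,3R)-1,3-dimethyl-2-methylidenecyclohexyl]-3-methylpent-2-en-1-yl methyl carbonate; 25 2-ethenyl-4-methoxy-3,6-bis(methoxymethoxy)phenol
Product: 26 (3S)-5-[(1R,3R)-1,3-dimethyl-2-methylidenecyclohexyl]-3-methylpent-1-en-3-yl 2-ethenyl-4-methoxy-3,6-bis(methoxymethoxy)phenyl ether
Conditions: Pd2(dba)3·CHCl3 (2 mol %), (R,R)-DACH-phenyl Trost ligand (6 mol %), CH2Cl2, rt, stopped at full conversion of 16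
Reagents that add atoms: none
Why: Palladium-catalysed asymmetric allylic alkylation of a phenol, in which zerovalent palladium ionizes the (Z)-carbonate to a π-allyl complex that the phenoxide should attack at the more substituted terminus before the complex equilibrates, so the chiral ligand together with the alkene geometry sets the (S) tertiary ether centre.

**Step 16**
Reactants: 26 (3S)-5-[(1R,3R)-1,3-dimethyl-2-methylidenecyclohexyl]-3-methylpent-1-en-3-yl 2-ethenyl-4-methoxy-3,6-bis(methoxymethoxy)phenyl ether
Product: 27 (2S)-2-{2-[(1R,3R)-1,3-dimethyl-2-methylidenecyclohexyl]ethyl}-6-methoxy-5,8-bis(methoxymethoxy)-2-methyl-2H-chromene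
Conditions: second-generation Grubbs catalyst RuCl2(=CHPh)(PCy3)(H2IMes) (5 mol %), CH2Cl2, 40 °C
Reagents that add atoms: none
Why: Ring-closing metathesis of the styrene with the vinyl group of the tertiary allyl ether closes the six-membered 2H-chromene ring; the stereocentre is not involved and the hindered 1,1-disubstituted ring methylene should stay inert.

**Step 17**
Reactants: 27 (2S)-2-{2-[(1R,3R)-1,3-dimethyl-2-methylidenecyclohexyl]ethyl}-6-methoxy-5,8-bis(methoxymethoxy)-2-methyl-2H-chromene
Product: 28 (2S)-2-{2-[(1R,3R)-1,3-dimethyl-2-methylidenecyclohexyl]ethyl}-6-methoxy-2-methyl-2H-chromene-5,8-diol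
Conditions: ZnBr2 (2.2 equiv), n-PrSH (4 equiv), CH2Cl2, 0 °C, argon; wash with degassed aq Na2S2O4
Reagents that add atoms: none
Why: Lewis acid/thiol cleavage of the two aryl MOM acetals at 0 °C is chosen to spare the tertiary allylic aryl ether of the chromene and the exocyclic alkene, and the air-sensitive hydroquinone is kept under argon with a reducing wash.

**Compound list**

1 | methyl (2S)-2-methyloxirane-2-carboxylate | COC(=O)[C@]1(C)CO1 | starting material
2 | 1,4-dibromobutane | BrCCCCBr | starting material
3 | butane-1,4-diylbis(magnesium bromide) | Br[Mg]CCCC[Mg]Br | intermediate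
4 | 1-[(2S)-2-methyloxiran-2-yl]cyclopentan-1-ol | OC1(CCCC1)[C@]1(C)CO1 | intermediate
5 | (2R)-2-(hydroxymethyl)-2-methylcyclohexan-1-one | O=C1CCCC[C@]1(C)CO | intermediate
6 | (1R)-1-methyl-2-oxocyclohexane-1-carbaldehyde | O=C1CCCC[C@]1(C)C=O | intermediate
7 | (2R)-2-ethenyl-2-methylcyclohexan-1-one | O=C1CCCC[C@]1(C)C=C | intermediate
8 | (1R)-1-ethenyl-1-methyl-2-methylidenecyclohexane | C=C1CCCC[C@]1(C)C=C | intermediate
9 | (6R)-1-(chloromethyl)-6-ethenyl-6-methylcyclohex-1-ene | ClCC1=CCCC[C@]1(C)C=C | intermediate
10 | (1R,3R)-1-ethenyl-1,3-dimethyl-2-methylidenecyclohexane | C=C1[C@H](C)CCC[C@]1(C)C=C | intermediate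
11 | but-2-yn-1-ol | CC#CCO | starting material
12 | sodium 2,2-bis(2-methoxyethoxy)-3-methyl-2,5-dihydro-1,2-oxaluminol-2-uide (cyclic alkenylalanate) | [Na+].CC1=CCO[Al-]1(OCCOC)OCCOC | intermediate
13 | (2Z)-3-iodobut-2-en-1-ol | C/C(I)=C/CO | intermediate
14 | 9-{2-[(1S,3R)-1,3-dimethyl-2-methylidenecyclohexyl]ethyl}-9-borabicyclo[3.3.1]nonane | C=C1[C@H](C)CCC[C@]1(C)CCB1C2CCCC1CCC2 | intermediate
15 | (2Z)-5-[(1R,3R)-1,3-dimethyl-2-methylidenecyclohexyl]-3-methylpent-2-en-1-ol | C=C1[C@H](C)CCC[C@]1(C)CC/C(C)=C\CO | intermediate
16 | (2Z)-5-[(1R,3R)-1,3-dimethyl-2-methylidenecyclohexyl]-3-methylpent-2-en-1-yl methyl carbonate | C=C1[C@H](C)CCC[C@]1(C)CC/C(C)=C\COC(=O)OC | intermediate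
17 | 2-methoxybenzene-1,4-diol | COc1cc(O)ccc1O | starting material
18 | 2-methoxy-1,4-bis(methoxymethoxy)benzene | COCOc1ccc(OCOC)c(OC)c1 | intermediate
19 | 1-bromo-4-methoxy-2,5-bis(methoxymethoxy)benzene | COCOc1cc(OC)c(OCOC)cc1Br | intermediate
20 | [4-methoxy-2,5-bis(methoxymethoxy)phenyl]lithium | [Li]c1cc(OCOC)c(OC)cc1OCOC | intermediate
21 | lithium trimethoxy[4-methoxy-2,5-bis(methoxymethoxy)phenyl]borate | [Li+].CO[B-](OC)(OC)c1cc(OCOC)c(OC)cc1OCOC | intermediate
22 | 4-methoxy-2,5-bis(methoxymethoxy)phenol | Oc1cc(OCOC)c(OC)cc1OCOC | intermediate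
23 | 2-(hydroxymethyl)-4-methoxy-3,6-bis(methoxymethoxy)phenol | OCc1c(O)c(OCOC)cc(OC)c1OCOC | intermediate
24 | 2-hydroxy-5-methoxy-3,6-bis(methoxymethoxy)benzaldehyde | O=Cc1c(O)c(OCOC)cc(OC)c1OCOC | intermediate
25 | 2-ethenyl-4-methoxy-3,6-bis(methoxymethoxy)phenol | C=Cc1c(O)c(OCOC)cc(OC)c1OCOC | intermediate
26 | (3S)-5-[(1R,3R)-1,3-dimethyl-2-methylidenecyclohexyl]-3-methylpent-1-en-3-yl 2-ethenyl-4-methoxy-3,6-bis(methoxymethoxy)phenyl ether | C=C1[C@H](C)CCC[C@]1(C)CC[C@@](C)(C=C)Oc1c(C=C)c(OCOC)c(OC)cc1OCOC | intermediate
27 | (2S)-2-{2-[(1R,3R)-1,3-dimethyl-2-methylidenecyclohexyl]ethyl}-6-methoxy-5,8-bis(methoxymethoxy)-2-methyl-2H-chromene | C=C1[C@H](C)CCC[C@]1(C)CC[C@@]1(C)C=Cc2c(OCOC)c(OC)cc(OCOC)c2O1 | intermediate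
28 | (2S)-2-{2-[(1R,3R)-1,3-dimethyl-2-methylidenecyclohexyl]ethyl}-6-methoxy-2-methyl-2H-chromene-5,8-diol | C=C1[C@H](C)CCC[C@]1(C)CC[C@@]1(C)C=Cc2c(O)c(OC)cc(O)c2O1 | target

**Totals**

Total step count: 17. Longest linear sequence: 11 steps (1, 2, 3, 4, 5, 6, 8, 9, 15, 16, 17).

**Steps most likely to fail**

Step 15. The doubly ortho-substituted phenoxide may attack the primary terminus of the π-allyl unit (linear ether), facial discrimination may be incomplete, or the tertiary ether may re-ionize and erode. The fallback sets out from 15 and returns at 27. Oxidation of 15 with MnO2 in CH2Cl2 should give (2Z)-5-[(1R,3R)-1,3-dimethyl-2-methylidenecyclohexyl]-3-methylpent-2-enal F1. Condensation of this enal with phenol 22 (PhB(OH)2, catalytic AcOH, toluene, reflux with water removal; ortho-quinone methide formation and oxa-6π electrocyclization) should give chromene 27 together with (2R)-2-{2-[(1R,3R)-1,3-dimethyl-2-methylidenecyclohexyl]ethyl}-6-methoxy-5,8-bis(methoxymethoxy)-2-methyl-2H-chromene F2. The two epimers would be separated by preparative HPLC on a chiral stationary phase. This gives up catalyst control at C2 for a robust ring construction and by-passes 23 to 26.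

Step 6. Methyl transfer may show poor facial selectivity (mismatch with the neighbouring quaternary centre) or direct SN2 displacement may compete. The fallback sets out from 6 and returns at 10. The Wittig reaction of 6 is run with one equivalent of ylide at −78 → 0 °C and ketone 7 is isolated. Condensation with SAMP should give (2S)-N-[(2R)-2-ethenyl-2-methylcyclohexylidene]-2-(methoxymethyl)pyrrolidin-1-amine F3. Deprotonation with LiN(iPr)2 and methylation with MeI at −100 °C (Enders hydrazone alkylation, auxiliary control; the auxiliary antipode is taken according to the usual model) should give (2S)-N-[(2R,6R)-2-ethenyl-2,6-dimethylcyclohexylidene]-2-(methoxymethyl)pyrrolidin-1-amine F4. Two-phase oxalic acid cleavage should give (2R,6R)-2-ethenyl-2,6-dimethylcyclohexan-1-one F5, and non-basic Lombardo methylenation (CH2Br2, Zn, TiCl4) should give 10 without epimerization next to the carbonyl.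

Step 5. Chlorohydrin formation or attack at the vinyl group may compete with the ene-type chlorination. The fallback sets out from 8 and returns at 9. Epoxidation with mCPBA (CH2Cl2, NaHCO3, 0 °C) should take the more electron-rich 1,1-disubstituted alkene and give (4R)-4-ethenyl-4-methyl-1-oxaspiro[2.5]octane F6 as both spiro epimers. Base-induced epoxide opening with LiNEt2 (Et2O, reflux), which can only remove a C3 hydrogen, should give [(6R)-6-ethenyl-6-methylcyclohex-1-en-1-yl]methanol F7. Mesylation (MsCl, Et3N) and displacement with LiCl in DMF should give 9.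

**Further compounds**

F1 | step 15 | (2Z)-5-[(1R,3R)-1,3-dimethyl-2-methylidenecyclohexyl]-3-methylpent-2-enal | C=C1[C@H](C)CCC[C@]1(C)CC/C(C)=C\C=O
F2 | step 15 | (2R)-2-{2-[(1R,3R)-1,3-dimethyl-2-methylidenecyclohexyl]ethyl}-6-methoxy-5,8-bis(methoxymethoxy)-2-methyl-2H-chromene | C=C1[C@H](C)CCC[C@]1(C)CC[C@]1(C)C=Cc2c(OCOC)c(OC)cc(OCOC)c2O1
F3 | step 6 | (2S)-N-[(2R)-2-ethenyl-2-methylcyclohexylidene]-2-(methoxymethyl)pyrrolidin-1-amine (C=N geometry not fixed) | C=C[C@@]1(C)CCCCC1=NN1CCC[C@H]1COC
F4 | step 6 | (2S)-N-[(2R,6R)-2-ethenyl-2,6-dimethylcyclohexylidene]-2-(methoxymethyl)pyrrolidin-1-amine (C=N geometry not fixed) | C=C[C@@]1(C)CCC[C@@H](C)C1=NN1CCC[C@H]1COC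
F5 | step 6 | (2R,6R)-2-ethenyl-2,6-dimethylcyclohexan-1-one | O=C1[C@H](C)CCC[C@]1(C)C=C
F6 | step 5 | (4R)-4-ethenyl-4-methyl-1-oxaspiro[2.5]octane (both configurations at the spiro carbon) | C=C[C@@]1(C)CCCCC12CO2
F7 | step 5 | [(6R)-6-ethenyl-6-methylcyclohex-1-en-1-yl]methanol | OCC1=CCCC[C@]1(C)C=C
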